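The target is disconnected at the C6–O and C7–O bonds of ring A. Because the oxygens on C5 and C8 stand para to each other, ring A can be carried as a 5,8-quinone, in which C6 and C7 are electrophilic vinylic carbons. A single treatment with methoxide then replaces two bromides and installs both missing ring A oxygens; reductive methylation afterwards restores the aromatic ring and hydrogenolysis frees the 4'-hydroxyl. The precursor is the 4'-benzyloxy-6,7-dibromoflavone-5,8-quinone. Its bromines are placed on the acetophenone before ring B is attached, so that electrophilic bromine never meets the benzyloxyphenyl ring or C3 of the pyranone.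

Key step: step 5

Remark on the design: both bromines are introduced by aromatic substitution on the starting acetophenone, and the quinone is unmasked only after the flavone is complete; the dibromoquinone and the dimethoxyquinone of the key step are unchanged in structure.

Assumption: the bromo-methoxy intermediate of the key step is written as the 7-bromo-6-methoxy isomer (first attack at C6, β to the more ketone-like C8 carbonyl); the other order of substitution would lead to the same product.

Step 1
Reactants: 1 1-(2-hydroxy-3,6-dimethoxyphenyl)ethanone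
Product: 3 1-(3,4-dibromo-6-hydroxy-2,5-dimethoxyphenyl)ethanone, via 1-(3-bromo-6-hydroxy-2,5-dimethoxyphenyl)ethanone 2 (not isolated)
Conditions: Br2 (2.2 equiv), NaOAc, AcOH, rt → 50 °C
Reagents that add atoms: bromine, BrBr
Why: Electrophilic aromatic bromination: the first bromine should enter para to the free phenol and the second should take the only remaining ring position, ortho to a methoxy group, while the acetate buffer removes HBr so that acid-catalysed enolisation and side-chain bromination of the acetyl group stay slow.

Step 2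
Reactants: 3 1-(3,4-dibromo-6-hydroxy-2,5-dimethoxyphenyl)ethanone; 4 4-(benzyloxy)benzoyl chloride
Product: 5 1-[4-(benzyloxy)phenyl]-3-(3,4-dibromo-6-hydroxy-2,5-dimethoxyphenyl)propane-1,3-dione
Conditions: LiN(SiMe3)2 (3.2 equiv), THF, −78 → −10 °C; then 4, −78 °C → rt; aq. HCl
Reagents that add atoms: none
Why: One-flask variant of the Baker–Venkataraman diketone synthesis: the lithium phenoxide–enolate dianion should be C-aroylated by the acid chloride, the third equivalent of base protects the diketone as its enolate, and the fully substituted ring offers no aryl C–H for metalation.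

Step 3
Reactants: 5 1-[4-(benzyloxy)phenyl]-3-(3,4-dibromo-6-hydroxy-2,5-dimethoxyphenyl)propane-1,3-dione
Product: 6 2-[4-(benzyloxy)phenyl]-6,7-dibromo-5,8-dimethoxy-4H-chromen-4-one
Conditions: p-TsOH·H2O (cat.), toluene, reflux, Dean–Stark
Reagents that add atoms: none
Why: Acid-catalysed cyclodehydration, the closing stage of the Baker–Venkataraman flavone synthesis: the phenol adds to the distal aryl ketone and water is lost, and a catalytic sulfonic acid in toluene should leave the benzyl aryl ether intact.

Step 4
Reactants: 6 2-[4-(benzyloxy)phenyl]-6,7-dibromo-5,8-dimethoxy-4H-chromen-4-one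
Product: 7 2-[4-(benzyloxy)phenyl]-6,7-dibromo-4H-chromene-4,5,8-trione
Conditions: (NH4)2Ce(NO3)6 (2.5–3 equiv), MeCN/H2O, 0 °C → rt
Reagents that add atoms: water, O
Why: Oxidative demethylation of a para-dimethoxyarene by tetravalent cerium: two one-electron oxidations of ring A, attack of water at C5 and C8 and loss of methanol should give the para-quinone, as known for 2,3-dibromo-1,4-dimethoxyarenes, and ring A with three oxygen donors is oxidised before ring B with one.

Step 5
Reactants: 7 2-[4-(benzyloxy)phenyl]-6,7-dibromo-4H-chromene-4,5,8-trione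
Product: 9 2-[4-(benzyloxy)phenyl]-6,7-dimethoxy-4H-chromene-4,5,8-trione, via 2-[4-(benzyloxy)phenyl]-7-bromo-6-methoxy-4H-chromene-4,5,8-trione 8 (not isolated)
Conditions: NaOMe (2.1 equiv), MeOH/THF, −40 → 0 °C; AcOH quench
Reagents that add atoms: sodium methoxide, [Na+].[O-]C
Why: Methoxide adds to C6, the vinylic carbon β to the C8 carbonyl, and the enolate so formed expels bromide to give 8; the same addition–elimination at C7, β to the C5 carbonyl, gives 9 (nucleophilic vinylic substitution at a vinylogous acyl bromide). The closest known reaction is the exchange of both halogens of 2,3-dihalo-1,4-naphthoquinones for alkoxy groups with sodium alkoxides. No ring is closed and no stereocentre is formed. The selectivity needed is attack at C6 and C7 instead of C8a or C2 of the pyranone; it is secured because loss of bromide is irreversible, whereas addition at C8a or C2 can only expel the ring oxygen as a tethered diketone enolate that is able to reclose, so such adducts should return to the productive pathway. Two equivalents of NaOMe, low temperature and an acidic quench keep the pyranone from prolonged contact with base, and the order in which the two bromides leave does not matter.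

Step 6
Reactants: 9 2-[4-(benzyloxy)phenyl]-6,7-dimethoxy-4H-chromene-4,5,8-trione
Product: 11 2-[4-(benzyloxy)phenyl]-5,6,7,8-tetramethoxy-4H-chromen-4-one, via 2-[4-(benzyloxy)phenyl]-5,8-dihydroxy-6,7-dimethoxy-4H-chromen-4-one 10 (not isolated)
Conditions: Na2S2O4, EtOAc/H2O, rt; then Me2SO4, K2CO3, acetone, reflux, Ar
Reagents that add atoms: dimethyl sulfate, COS(=O)(=O)OC
Why: Dithionite reduction of the quinone to hydroquinone 10 followed by Williamson-type O-methylation of both phenols, including the hydrogen-bonded one at C5, should fix ring A in its aromatic tetramethoxy form, with inert gas keeping 10 from reoxidising.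

Step 7
Reactants: 11 2-[4-(benzyloxy)phenyl]-5,6,7,8-tetramethoxy-4H-chromen-4-one
Product: 12 2-(4-hydroxyphenyl)-5,6,7,8-tetramethoxy-4H-chromen-4-one (4'-hydroxy-5,6,7,8-tetramethoxyflavone)
Conditions: H2 (1 atm), 10% Pd/C, EtOAc/MeOH, rt
Reagents that add atoms: none
Why: Catalytic hydrogenolysis of the benzyl aryl ether should free the 4'-phenol, the methyl ethers being inert and the C2=C3 bond of the flavone being reduced much more slowly when the reaction is stopped after one equivalent of hydrogen.

Compound list
1 | 1-(2-hydroxy-3,6-dimethoxyphenyl)ethanone | CC(=O)c1c(O)c(OC)ccc1OC | starting material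
2 | 1-(3-bromo-6-hydroxy-2,5-dimethoxyphenyl)ethanone | CC(=O)c1c(O)c(OC)cc(Br)c1OC | intermediate
3 | 1-(3,4-dibromo-6-hydroxy-2,5-dimethoxyphenyl)ethanone | CC(=O)c1c(O)c(OC)c(Br)c(Br)c1OC | intermediate
4 | 4-(benzyloxy)benzoyl chloride | O=C(Cl)c1ccc(OCc2ccccc2)cc1 | starting material
5 | 1-[4-(benzyloxy)phenyl]-3-(3,4-dibromo-6-hydroxy-2,5-dimethoxyphenyl)propane-1,3-dione | O=C(CC(=O)c1ccc(OCc2ccccc2)cc1)c1c(O)c(OC)c(Br)c(Br)c1OC | intermediate
6 | 2-[4-(benzyloxy)phenyl]-6,7-dibromo-5,8-dimethoxy-4H-chromen-4-one | COc1c(Br)c(Br)c(OC)c2oc(-c3ccc(OCc4ccccc4)cc3)cc(=O)c12 | intermediate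
7 | 2-[4-(benzyloxy)phenyl]-6,7-dibromo-4H-chromene-4,5,8-trione | O=C1C(Br)=C(Br)C(=O)C2=C1C(=O)C=C(c1ccc(OCc3ccccc3)cc1)O2 | intermediate
8 | 2-[4-(benzyloxy)phenyl]-7-bromo-6-methoxy-4H-chromene-4,5,8-trione | O=C1C(OC)=C(Br)C(=O)C2=C1C(=O)C=C(c1ccc(OCc3ccccc3)cc1)O2 | intermediate
9 | 2-[4-(benzyloxy)phenyl]-6,7-dimethoxy-4H-chromene-4,5,8-trione | O=C1C(OC)=C(OC)C(=O)C2=C1C(=O)C=C(c1ccc(OCc3ccccc3)cc1)O2 | intermediate
10 | 2-[4-(benzyloxy)phenyl]-5,8-dihydroxy-6,7-dimethoxy-4H-chromen-4-one | COc1c(OC)c(O)c2c(=O)cc(-c3ccc(OCc4ccccc4)cc3)oc2c1O | intermediate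
11 | 2-[4-(benzyloxy)phenyl]-5,6,7,8-tetramethoxy-4H-chromen-4-one | COc1c(OC)c(OC)c2c(=O)cc(-c3ccc(OCc4ccccc4)cc3)oc2c1OC | intermediate
12 | 2-(4-hydroxyphenyl)-5,6,7,8-tetramethoxy-4H-chromen-4-one | COc1c(OC)c(OC)c2c(=O)cc(-c3ccc(O)cc3)oc2c1OC | target

Total step count: 7. Longest linear sequence: 7 steps (1 to 12).

Steps most likely to fail

Step 5. Methoxide may add at C8a or C2 and open the pyranone faster than it can reclose, or the reaction may stall after the first substitution because the new C6 methoxy group lowers the electrophilicity of C7. The fallback gives up the quinone and places the two oxygens on the aromatic ring by copper catalysis. It sets out from 3: NaOMe with catalytic CuBr in DMF/MeOH at about 110 °C should replace both aryl bromides (Ullmann-type methoxylation of a bromophenol) to give 1-(2-hydroxy-3,4,5,6-tetramethoxyphenyl)ethanone F1. Aroylation of F1 with 4 under LiN(SiMe3)2 in THF, as in step 2, should give 1-[4-(benzyloxy)phenyl]-3-(2-hydroxy-3,4,5,6-tetramethoxyphenyl)propane-1,3-dione F2. Cyclodehydration of F2 with catalytic p-TsOH in refluxing toluene comes back to the route at 11.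

Step 4. Electron transfer from the doubly brominated, acyl-substituted ring A to tetravalent cerium may be slow, so that unselective oxidation or hydrolytic degradation of the product competes. The fallback separates demethylation from oxidation. It sets out from 6: MgI2 in Et2O/toluene at about 80 °C should cleave only the C5 methyl ether, which is chelated to the C4 carbonyl, to give 2-[4-(benzyloxy)phenyl]-6,7-dibromo-5-hydroxy-8-methoxy-4H-chromen-4-one F3. This para-methoxyphenol is far easier to oxidise than the diether, and PhI(OAc)2 in MeCN/H2O at 0 °C should convert it into the para-quinone with loss of methanol, coming back to the route at 7.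

Step 1. The second ring bromination, at a position para to the acetyl group, may be slow enough for side-chain bromination of the methyl ketone to compete. The fallback moves the halogenation to the quinone stage. It sets out from 1, which is aroylated with 4 under LiN(SiMe3)2 in THF to 1-[4-(benzyloxy)phenyl]-3-(2-hydroxy-3,6-dimethoxyphenyl)propane-1,3-dione F4. Cyclodehydration (catalytic p-TsOH, toluene, reflux) should give 2-[4-(benzyloxy)phenyl]-5,8-dimethoxy-4H-chromen-4-one F5, and (NH4)2Ce(NO3)6 in MeCN/H2O should oxidise F5 to 2-[4-(benzyloxy)phenyl]-4H-chromene-4,5,8-trione F6. Br2 in AcOH in the dark should add across C6=C7 to give racemic trans-2-[4-(benzyloxy)phenyl]-6,7-dibromo-6,7-dihydro-4H-chromene-4,5,8-trione F7. NaOAc should remove HBr to give 2-[4-(benzyloxy)phenyl]-7-bromo-4H-chromene-4,5,8-trione F8, written as the 7-bromo isomer although the position of the first bromine is immaterial. A second addition of Br2 should give racemic 2-[4-(benzyloxy)phenyl]-6,7,7-tribromo-6,7-dihydro-4H-chromene-4,5,8-trione F9, and a second loss of HBr with NaOAc comes back to the route at 7. The quinone double bond has to react before ring B and C3 in this variant, which is why it is held in reserve.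

Further compounds
F1 | step 5 | 1-(2-hydroxy-3,4,5,6-tetramethoxyphenyl)ethanone | CC(=O)c1c(O)c(OC)c(OC)c(OC)c1OC
F2 | step 5 | 1-[4-(benzyloxy)phenyl]-3-(2-hydroxy-3,4,5,6-tetramethoxyphenyl)propane-1,3-dione | O=C(CC(=O)c1ccc(OCc2ccccc2)cc1)c1c(O)c(OC)c(OC)c(OC)c1OC
F3 | step 4 | 2-[4-(benzyloxy)phenyl]-6,7-dibromo-5-hydroxy-8-methoxy-4H-chromen-4-one | COc1c(Br)c(Br)c(O)c2c(=O)cc(-c3ccc(OCc4ccccc4)cc3)oc12
F4 | step 1 | 1-[4-(benzyloxy)phenyl]-3-(2-hydroxy-3,6-dimethoxyphenyl)propane-1,3-dione | O=C(CC(=O)c1ccc(OCc2ccccc2)cc1)c1c(O)c(OC)ccc1OC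
F5 | step 1 | 2-[4-(benzyloxy)phenyl]-5,8-dimethoxy-4H-chromen-4-one | COc1ccc(OC)c2oc(-c3ccc(OCc4ccccc4)cc3)cc(=O)c12
F6 | step 1 | 2-[4-(benzyloxy)phenyl]-4H-chromene-4,5,8-trione | O=C1C=CC(=O)C2=C1C(=O)C=C(c1ccc(OCc3ccccc3)cc1)O2
F7 | step 1 | trans-2-[4-(benzyloxy)phenyl]-6,7-dibromo-6,7-dihydro-4H-chromene-4,5,8-trione (racemic, one enantiomer drawn) | O=C1[C@H](Br)[C@@H](Br)C(=O)C2=C1C(=O)C=C(c1ccc(OCc3ccccc3)cc1)O2
F8 | step 1 | 2-[4-(benzyloxy)phenyl]-7-bromo-4H-chromene-4,5,8-trione | O=C1C=C(Br)C(=O)C2=C1C(=O)C=C(c1ccc(OCc3ccccc3)cc1)O2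
F9 | step 1 | 2-[4-(benzyloxy)phenyl]-6,7,7-tribromo-6,7-dihydro-4H-chromene-4,5,8-trione (racemic, one enantiomer drawn) | O=C1[C@H](Br)C(Br)(Br)C(=O)C2=C1C(=O)C=C(c1ccc(OCc3ccccc3)cc1)O2
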